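## Structural features

The target 21 is an achiral dimer: two identical 7-acetyl-3,6,8-trihydroxy-4,4-dimethylnaphthalen-1(4H)-one halves are joined by one CH2 group between their C2 atoms. In each half ring A is an acylresorcinol (hydroxyls on C6 and C8, acetyl on C7, only C5 unsubstituted). Ring B is the enol of a cyclic 1,3-diketone (C1 ketone, C3 enol) whose quaternary gem-dimethyl carbon C4 sits directly on the arene carbon C4a. There is no stereocentre, so no stereocentres stand next to each other and nothing can epimerise; the problems are regiochemical. The fragile parts are the methylene-bis(enol) unit, which can fragment by retro-Michael reaction or close to a pyran under dehydrating acid, the electron-rich phenols, and the 4,4-dimethyl dienone-type ring B, which should not meet superacid. The real difficulty is the crowded ring A beside a quaternary carbon, the acetyl group between two hydroxyls, the choice between the two ring B oxygens, and doing every operation twice. The key step uses two facts: the shared C4a=C8a bond is the enone double bond (to C1) of a ring B cyclohexadienone, and the C6/C8 oxygen pattern of ring A is that of a 1,1-dialkoxy-3-silyloxybutadiene spanning C5 to C8.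

## Logic of the disconnections

21 to 20. The four O–CH3 bonds on C3 and C8 of both halves are cut. The vinylogous acid and the peri phenol stay masked to the end because, once free, they invite pyran formation and retro-Michael cleavage. The gain is a neutral precursor that survives acylation. The demand is a dealkylation that attacks the methyl carbon, since C3 itself is flanked by C4 and the bridge.

20 to 18. The two C7–acetyl bonds are cut. Ring A comes out of the annulation with C7 free, and C7 is the only accessible activated position: C5 lies peri to the gem-dimethyl group. This removes two carbons per half and leaves a resorcinol monoether with a free C6 hydroxyl. The forward step must be an ortho-selective C-acylation of a phenol deactivated by the C1 carbonyl.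

18 to 9 and 16. In each half C4a–C5 and C8–C8a are cut, which removes both rings A. Ring B with its quaternary carbon and the bridge then comes from a simple dione, and no aryl–quaternary carbon bond has to be made. Four rings become two. The forward step needs a dienophile with C1 as ketone and a leaving group on C8a, and a way to lose HBr although H and Br end up cis.

9 to 8 to 6. The C6–Br bonds and the C5=C6 unsaturation are taken back to a saturated ketone. C6 is the only enolisable position of 6, so halogen and unsaturation can be placed there unambiguously. The forward steps are a double bromination and one elimination per ring.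

6 to 4, through 5. The O–CH3 bonds on C3 are cut. The ether must sit on the carbonyl beside C4 so that the C1 ketone keeps its enolisable C6. Direct etherification prefers the other oxygen, so the forward step must reverse the steric bias; passing through the symmetrically O-alkylated cation 5 does this.

4 to 1 and 2. Both C2–CH2 bonds are cut. This is the condensation of an acidic 1,3-dione with formaldehyde and leads to two commercial materials.

16 to 15 to 13 to 10 and 11. The Si–O bond, the two C–OMe bonds and the C2–C3 bond of the butenone are cut in turn. The 1,1-dimethoxy-3-silyloxy pattern requires the ketene acetal ketone 15, which comes from an acylated 1,1-dichloroalkene.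

## Other disconnections considered

Alternative 1: The cut is C4a–C8a in both rings A. In the forward sense KOH in methanol opens the two pyranone rings of A2 to triketo esters, and each C8a methylene condenses on the C4a ketone to give the bis(resorcylate) A1.
- In its favour: it is polyketide-like, uses mild reagents, delivers both phenols of ring A free, and has no elimination problem and no cycloaddition at a neopentyl carbon. On protecting-group economy in ring A it is better than the chosen plan.
- Against it: the C4a ketone is flanked by the quaternary carbon, and the C(=O)–CMe2–C(=O) unit of A2 is a non-enolisable 1,3-diketone, the classic substrate for retro-Claisen cleavage by methoxide or hydroxide. Several other aldol modes of the polyketone chain compete.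
- Comparison: A1 still lacks both rings B and both acetyl groups, so a double Dieckmann closure and a double acylation follow, whereas 18 already has all four rings. A2 is also much harder to reach than 9. Overall this is the longer and less controlled route.

Alternative 2: The cut is C1–C8a in both halves. The bis(beta-keto ester) A4 is obtained from the beta-keto ester A5 and formaldehyde, and P2O5 in MeSO3H closes both rings B by Friedel–Crafts acylation to give A3.
- In its favour: the attacked arene carbon is ortho to one methoxy group and para to the other, the two ortho positions are equivalent, and the aryl–CMe2 bond comes from simple alkylation of an arylacetic ester. The C3 enol appears free, so the regiochemical detour of step 2 is not needed, and there is no elimination from a cis-fused adduct. On the number of steps to the tetracycle it equals the chosen plan or is shorter, and its ring closure is electronically better matched than a cycloaddition at C4a.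
- Against it: A4 is a 1,5-diketone in a hot dehydrating acid, so closure to a 4H-pyran or a dihydropyranone competes with the acylation, and an ester is a weak acylating agent.
- Comparison: A3 has no free phenol, so the C7 acylation has no chelate to direct it between two methoxy groups, and four aryl ethers must be cleaved. In 18 the free C6 hydroxyl directs the acylation and every remaining ether is carbonyl-activated. The two plans are close; the chosen one is preferred for the controlled endgame.

Alternative 3: The cuts are C5–C6 and C7–C8. LiN(iPr)2 deprotonates the C4a methyl group of the bis(dienone ester) A7, the carbanion adds to the acetal carbon of 15, and a Claisen closure of C7 onto the C8 ester gives A6.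
- In its favour: the acetyl group arrives with ring A, O6 and O8 are differentiated at once, and no Friedel–Crafts step is needed. After the key step only demethylation remains, so the endgame is one step shorter than in the chosen plan; here it is better. It uses the same ketone 15.
- Against it: A7 is a fully substituted dienone ester with no short access. The amide base and the carbanion can attack the dienone or the C3 vinylogous ester, the acceptor is a hindered beta,beta-dialkoxy enone, and the annulation must succeed twice with four or more equivalents of base.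
- Comparison: the chosen plan has the longer endgame but a precursor made in four steps from a commercial dione, and its key step runs without strong base.

Key step: step 8

Remarks on the chemistry:
- Compounds 4 and 21 are tautomeric vinylogous acids; each is drawn as one enol form.
- Methyl acetoacetate gives dienes that carry a silyloxy group on the ketene acetal carbon, not the 6-hydroxy-8-methoxy pattern of 18. Diene 16 is the silyl enol ether of 15, so 15 is made from 10 and 11.
- O-Methylation of the unsymmetrical dione goes by preference to the oxygen remote from C4. That would leave the ketone beside the quaternary carbon with no enolisable position, so step 2 is designed to give the other isomer.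
- In 17 the hydrogen on C4a and the bromine on C8a are cis, so anti elimination is impossible. Aromatisation is therefore routed through loss of methanol first.

## Route

Step 1
Reactants: 1 4,4-dimethylcyclohexane-1,3-dione (2 equiv); 2 formaldehyde
Product: 4 2,2'-methylenebis(3-hydroxy-4,4-dimethylcyclohex-2-en-1-one), via 4,4-dimethyl-2-methylidenecyclohexane-1,3-dione 3 (not isolated)
Conditions: 37% aq. HCHO (0.5 equiv), piperidine (cat.), EtOH–H2O, rt
Reagents that add atoms: none
Why: Knoevenagel condensation of the acidic dione with formaldehyde gives the alkylidene dione 3, which is trapped at once by a second dione in a Michael addition; no stereocentre is formed and the bis(enol) should crystallise from the medium.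

Step 2
Reactants: 4 2,2'-methylenebis(3-hydroxy-4,4-dimethylcyclohex-2-en-1-one)
Product: 6 2,2'-methylenebis(3-methoxy-4,4-dimethylcyclohex-2-en-1-one), via bis(1,3-dimethoxycyclohexenylium) bis(tetrafluoroborate) 5 (not isolated)
Conditions: Me3OBF4 (5 equiv), 2,6-di-tert-butyl-4-methylpyridine (2.2 equiv), CH2Cl2, 0 °C to rt; then cold sat. aq. NaHCO3
Reagents that add atoms: trimethyloxonium tetrafluoroborate, C[O+](C)C.F[B-](F)(F)F; water, O
Why: Proposed new method: exhaustive O-methylation turns each ring, whichever oxygen reacts first, into the same 1,3-dimethoxyallyl cation 5, and water should then add to the terminus C1 beside the C6 methylene and not to C3 beside the quaternary carbon, so that loss of methanol from the hemiketal leaves the ketone on C1 and the ether on C3; the closest known reaction type is O-alkylation of vinylogous esters with trialkyloxonium salts and hydrolysis of the resulting 1,3-dialkoxyallyl cations to vinylogous esters.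

Step 3
Reactants: 6 2,2'-methylenebis(3-methoxy-4,4-dimethylcyclohex-2-en-1-one)
Product: 8 2,2'-methylenebis(6,6-dibromo-3-methoxy-4,4-dimethylcyclohex-2-en-1-one), via bis(6-bromo ketone) 7 (not isolated)
Conditions: LiN(iPr)2 (2.2 equiv), THF, −78 °C, then NBS (2.2 equiv); LiN(SiMe3)2 (2.2 equiv), −78 °C, then NBS (2.2 equiv), −78 to 0 °C; aq. NH4Cl
Reagents that add atoms: N-bromosuccinimide, O=C1CCC(=O)N1Br
Why: C6 is the only enolisable position (C4 is quaternary, C2 fully substituted), so kinetic alpha-prime deprotonation of the vinylogous ester and bromination of the lithium enolate with NBS are regiodefined; the more acidic C6–H of 7 is then removed by the silylamide and brominated again, which also erases the stereocentres of 7.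

Step 4
Reactants: 8 2,2'-methylenebis(6,6-dibromo-3-methoxy-4,4-dimethylcyclohex-2-en-1-one)
Product: 9 2,2'-methylenebis(6-bromo-3-methoxy-4,4-dimethylcyclohexa-2,5-dien-1-one)
Conditions: DBU (3 equiv), PhMe, 60 °C
Reagents that add atoms: none
Why: E2 dehydrobromination of the alpha,alpha-dibromo ketone gives the alpha-bromo enone; only C5 carries beta-hydrogens, so the new double bond can form only at C5=C6, and the non-nucleophilic amidine should leave the vinylogous ester untouched.

Step 5
Reactants: 10 acetyl chloride; 11 1,1-dichloroethene
Product: 13 4,4-dichlorobut-3-en-2-one, via 4,4,4-trichlorobutan-2-one 12 (not isolated)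
Conditions: AlCl3 (1.1 equiv), CH2Cl2, 0 °C to rt; ice water; then distillation (loss of HCl)
Reagents that add atoms: none
Why: AlCl3-mediated Friedel–Crafts-type acylation of the alkene at its CH2 terminus with chloride capture at the dichlorinated carbon gives 12, which loses HCl on distillation to the conjugated dichlorovinyl ketone.

Step 6
Reactants: 13 4,4-dichlorobut-3-en-2-one
Product: 15 4,4-dimethoxybut-3-en-2-one, via 4-chloro-4-methoxybut-3-en-2-one 14 (not isolated)
Conditions: NaOMe (2.1 equiv), MeOH, 0 °C to rt
Reagents that add atoms: sodium methoxide, C[O-].[Na+]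
Why: Two successive conjugate addition–elimination reactions of methoxide at C4 replace both chlorides; the double-bond geometry of 14 is irrelevant because the product has two identical groups on C4.

Step 7
Reactants: 15 4,4-dimethoxybut-3-en-2-one
Product: 16 1,1-dimethoxy-3-(trimethylsilyloxy)buta-1,3-diene
Conditions: Me3SiOTf (1.1 equiv), Et3N (1.5 equiv), Et2O, 0 °C; distillation
Reagents that add atoms: trimethylsilyl trifluoromethanesulfonate, C[Si](C)(C)OS(=O)(=O)C(F)(F)F
Why: Amine-mediated soft enolisation and O-silylation of the methyl ketone (silyl enol ether formation); the methyl group is the only enolisable position, so a single diene should form.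

Step 8
Reactants: 9 2,2'-methylenebis(6-bromo-3-methoxy-4,4-dimethylcyclohexa-2,5-dien-1-one); 16 1,1-dimethoxy-3-(trimethylsilyloxy)buta-1,3-diene (6 equiv)
Product: 18 2,2'-methylenebis(6-hydroxy-3,8-dimethoxy-4,4-dimethylnaphthalen-1(4H)-one), via cis-fused bis(cycloadduct) 17 (not isolated)
Conditions: PhMe, 130 °C, sealed tube; then CF3CO2H, CH2Cl2, 0 °C to rt; then Et3N, rt
Reagents that add atoms: none
Why: Each bromo enone unit of 9 should react with the electron-rich diene in a normal-demand, concerted but strongly asynchronous [4+2] cycloaddition (at the polar limit a Mukaiyama–Michael addition followed by ring closure), the CH2 terminus C5 of the diene bonding to the enone beta-carbon C4a and the ketene acetal carbon C8 to the bromine-bearing alpha-carbon C8a. The closest known reaction type is the Diels–Alder benzannulation of 1,1-dialkoxy-3-silyloxybuta-1,3-dienes with alpha-halo enones and haloquinones. Each ring A is closed by this intermolecular cycloaddition, in which the bonds C4a–C5 and C8–C8a complete a six-membered carbocycle that is cis-fused to ring B in 17. The only new stereocentres, C4a and C8a of 17, are set cis by suprafacial addition to the ring alkene and are erased on aromatisation, so their configuration is of no consequence. Because H on C4a and Br on C8a are cis, the acid first expels methanol from the C8 ketal and unmasks the C6 silyl enol ether; in the resulting dienol the C8a–Br bond is allylic to a diene, so HBr can leave by ionisation to a cyclohexadienyl cation and proton loss, with Et3N taking up the acid. The step needs regioselectivity, which the matched polarisation of diene and enone secures and the bromine reinforces, and chemoselectivity for C4a=C8a over C2=C3, which is secured because C2=C3 is tetrasubstituted and carries the donor methoxy group. The vinylogous ester character of C1 and the quaternary C4 make the enone sluggish, which is why a large excess of the very nucleophilic diene and heat in a closed vessel are used.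

Step 9
Reactants: 18 2,2'-methylenebis(6-hydroxy-3,8-dimethoxy-4,4-dimethylnaphthalen-1(4H)-one)
Product: 20 2,2'-methylenebis(7-acetyl-6-hydroxy-3,8-dimethoxy-4,4-dimethylnaphthalen-1(4H)-one), via bis(difluoroboron chelate) 19 (not isolated)
Conditions: Ac2O (6 equiv), BF3·OEt2 (8 equiv), 70 °C; then NaOAc, MeOH–H2O, 60 °C
Reagents that add atoms: acetic anhydride, CC(=O)OC(C)=O
Why: O-Acetylation of the C6 phenol and BF3-promoted Fries rearrangement (or direct Friedel–Crafts acylation) should place the acetyl group on C7, ortho to the hydroxyl, because the other ortho position C5 is shielded by the peri gem-dimethyl group; the product is held as the difluoroboron chelate 19, which blocks a second acylation and is cleaved in the buffered methanolic work-up.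

Step 10
Reactants: 20 2,2'-methylenebis(7-acetyl-6-hydroxy-3,8-dimethoxy-4,4-dimethylnaphthalen-1(4H)-one)
Product: 21 2,2'-methylenebis(7-acetyl-3,6,8-trihydroxy-4,4-dimethylnaphthalen-1(4H)-one)
Conditions: BBr3 (12 equiv), CH2Cl2, −78 °C to rt; then H2O, 0 °C
Reagents that add atoms: none
Why: BBr3 binds the carbonyl and ether oxygens and bromide removes the methyl groups by SN2 attack at carbon, so the C8 aryl ethers (held between two carbonyls) and the C3 vinylogous esters are cleaved without any nucleophile having to reach the hindered C3; aryl ketones, the bridge and the quaternary carbons are inert to the reagent.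

## Compound list

1 | 4,4-dimethylcyclohexane-1,3-dione | CC1(C)CCC(=O)CC1=O | starting material
2 | formaldehyde | C=O | starting material
3 | 4,4-dimethyl-2-methylidenecyclohexane-1,3-dione (not isolated) | C=C1C(=O)CCC(C)(C)C1=O | intermediate
4 | 2,2'-methylenebis(3-hydroxy-4,4-dimethylcyclohex-2-en-1-one), one bis(enol) tautomer of 2,2'-methylenebis(4,4-dimethylcyclohexane-1,3-dione) | CC1(C)CCC(=O)C(CC2=C(O)C(C)(C)CCC2=O)=C1O | intermediate
5 | 2,2'-methylenebis(1,3-dimethoxy-4,4-dimethylcyclohex-2-en-1-ylium) bis(tetrafluoroborate) (not isolated) | COC1=C(CC2=C(OC)C(C)(C)CCC2=[O+]C)C(=[O+]C)CCC1(C)C.F[B-](F)(F)F.F[B-](F)(F)F | intermediate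
6 | 2,2'-methylenebis(3-methoxy-4,4-dimethylcyclohex-2-en-1-one) | COC1=C(CC2=C(OC)C(C)(C)CCC2=O)C(=O)CCC1(C)C | intermediate
7 | 2,2'-methylenebis(6-bromo-3-methoxy-4,4-dimethylcyclohex-2-en-1-one) (not isolated; mixture of diastereomers, configuration at C6 and C6' undefined) | COC1=C(CC2=C(OC)C(C)(C)CC(Br)C2=O)C(=O)C(Br)CC1(C)C | intermediate
8 | 2,2'-methylenebis(6,6-dibromo-3-methoxy-4,4-dimethylcyclohex-2-en-1-one) | COC1=C(CC2=C(OC)C(C)(C)CC(Br)(Br)C2=O)C(=O)C(Br)(Br)CC1(C)C | intermediate
9 | 2,2'-methylenebis(6-bromo-3-methoxy-4,4-dimethylcyclohexa-2,5-dien-1-one) | COC1=C(CC2=C(OC)C(C)(C)C=C(Br)C2=O)C(=O)C(Br)=CC1(C)C | intermediate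
10 | acetyl chloride | CC(=O)Cl | starting material
11 | 1,1-dichloroethene | C=C(Cl)Cl | starting material
12 | 4,4,4-trichlorobutan-2-one (not isolated) | CC(=O)CC(Cl)(Cl)Cl | intermediate
13 | 4,4-dichlorobut-3-en-2-one | CC(=O)C=C(Cl)Cl | intermediate
14 | 4-chloro-4-methoxybut-3-en-2-one (not isolated; either double-bond geometry) | CC(=O)C=C(Cl)OC | intermediate
15 | 4,4-dimethoxybut-3-en-2-one | CC(=O)C=C(OC)OC | intermediate
16 | 1,1-dimethoxy-3-(trimethylsilyloxy)buta-1,3-diene | C=C(O[Si](C)(C)C)C=C(OC)OC | intermediate
17 | 2,2'-methylenebis[8a-bromo-3,8,8-trimethoxy-4,4-dimethyl-6-(trimethylsilyloxy)-4a,5,8,8a-tetrahydronaphthalen-1(4H)-one], each half cis-fused (H on C4a and Br on C8a on the same face); not isolated; one of the two diastereomers that differ in the relative configuration of the halves is drawn, racemic | COC1=C(CC3=C(OC)C(C)(C)[C@@H]4CC(O[Si](C)(C)C)=CC(OC)(OC)[C@]4(Br)C3=O)C(=O)[C@@]2(Br)C(OC)(OC)C=C(O[Si](C)(C)C)C[C@H]2C1(C)C | intermediate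
18 | 2,2'-methylenebis(6-hydroxy-3,8-dimethoxy-4,4-dimethylnaphthalen-1(4H)-one) | COc1cc(O)cc2c1C(=O)C(CC1=C(OC)C(C)(C)c3cc(O)cc(OC)c3C1=O)=C(OC)C2(C)C | intermediate
19 | bis(difluoroboron chelate) of 20, with an O6–BF2–O(acetyl) six-membered chelate ring in each half (not isolated) | COc1c2C(C)=[O+][B-](F)(F)Oc2cc2c1C(=O)C(CC1=C(OC)C(C)(C)c3cc4O[B-](F)(F)[O+]=C(C)c4c(OC)c3C1=O)=C(OC)C2(C)C | intermediate
20 | 2,2'-methylenebis(7-acetyl-6-hydroxy-3,8-dimethoxy-4,4-dimethylnaphthalen-1(4H)-one) | COc1c(C(C)=O)c(O)cc2c1C(=O)C(CC1=C(OC)C(C)(C)c3cc(O)c(C(C)=O)c(OC)c3C1=O)=C(OC)C2(C)C | intermediate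
21 | 2,2'-methylenebis(7-acetyl-3,6,8-trihydroxy-4,4-dimethylnaphthalen-1(4H)-one) | CC(=O)c1c(O)cc2c(c1O)C(=O)C(CC1=C(O)C(C)(C)c3cc(O)c(C(C)=O)c(O)c3C1=O)=C(O)C2(C)C | target

## Step count and least certain steps

Total: 10 steps. Longest linear sequence: 7 steps (steps 1, 2, 3, 4, 8, 9, 10); the diene branch is steps 5 to 7.

**Step 2 (proposed new method).** The second O-methylation may stall at the carbonyl oxygen beside the quaternary carbon, or water may add in part at the hindered terminus or attack a methyl group, so that regiocontrol in the hydrolysis is eroded. The fallback uses known chemistry and sets out from 4. Unselective O-methylation with (trimethylsilyl)diazomethane in toluene–methanol should give 6 together with the unsymmetrical bis(enol ether) 2-[(2-methoxy-3,3-dimethyl-6-oxocyclohex-1-en-1-yl)methyl]-3-methoxy-6,6-dimethylcyclohex-2-en-1-one F1 and 2,2'-methylenebis(3-methoxy-6,6-dimethylcyclohex-2-en-1-one) F2. Compound 6 is separated by chromatography, and F1 and F2 are hydrolysed with 1 M HCl in THF back to 4 and recycled. The fallback comes back to the route at 6.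

**Step 8 (key step).** The cycloaddition may fail to start at the neopentyl carbon C4a of a vinylogous ester enone while the diene is consumed by thermal decomposition or protodesilylation, or aromatisation may stall at the bromide because H and Br are cis. The fallback replaces bromine by a sulfinyl group, which activates the enone and leaves by thermal syn elimination, and sets out from 6.
- Double sulfenylation with LiN(SiMe3)2 and PhSSPh gives 2,2'-methylenebis[3-methoxy-4,4-dimethyl-6,6-bis(phenylsulfanyl)cyclohex-2-en-1-one] F3.
- Oxidation of one sulfur per ring with mCPBA and warming (sulfoxide syn elimination) gives 2,2'-methylenebis[3-methoxy-4,4-dimethyl-6-(phenylsulfanyl)cyclohexa-2,5-dien-1-one] F4.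
- A second mCPBA oxidation gives 2,2'-methylenebis[3-methoxy-4,4-dimethyl-6-(phenylsulfinyl)cyclohexa-2,5-dien-1-one] F5, a mixture of sulfur epimers.
- Cycloaddition of F5 with 16 in toluene, loss of benzenesulfenic acid from the cis adduct on heating and acid-induced loss of methanol return to the route at 18.

**Step 3.** Proton exchange between enolate and monobromide may give mixtures of un-, mono- and dibrominated rings, and the brominating agent may attack the C2=C3 enol ether. The fallback dehydrogenates first and sets out from 6.
- LiN(SiMe3)2 and Me3SiCl give bis[2-methoxy-3,3-dimethyl-6-(trimethylsilyloxy)cyclohexa-1,5-dien-1-yl]methane F6.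
- Saegusa–Ito oxidation (Pd(OAc)2 cat., O2, DMSO) gives 2,2'-methylenebis(3-methoxy-4,4-dimethylcyclohexa-2,5-dien-1-one) F7.
- Alpha-iodination with I2 and pyridine gives 2,2'-methylenebis(6-iodo-3-methoxy-4,4-dimethylcyclohexa-2,5-dien-1-one) F8.
- F8 takes the place of 9 in step 8 (loss of HI instead of HBr), and the route is rejoined at 18.

**Step 9.** Acylation of the ring deactivated by the C1 carbonyl may be slow, and prolonged heating with BF3 may cleave or scramble the methylene bridge or cleave ethers prematurely. The fallback avoids electrophilic acylation and sets out from 18.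
- Iodination with N-iodosuccinimide in MeCN at 0 °C gives 2,2'-methylenebis(6-hydroxy-7-iodo-3,8-dimethoxy-4,4-dimethylnaphthalen-1(4H)-one) F9.
- Stille coupling with tributyl(1-ethoxyvinyl)stannane and Pd(PPh3)4 in toluene at 90 °C gives 2,2'-methylenebis[7-(1-ethoxyethenyl)-6-hydroxy-3,8-dimethoxy-4,4-dimethylnaphthalen-1(4H)-one] F10.
- Hydrolysis with 1 M HCl in THF returns to the route at 20.

**Step 10.** Cleavage of the hindered C3 vinylogous ethers may be incomplete, and the freed bis(enol) may cyclodehydrate to a pyran during the acidic work-up. The fallback separates the two kinds of ether and sets out from 20. BCl3 in CH2Cl2 at −78 to 0 °C cleaves only the chelated C8 ethers to give 2,2'-methylenebis(7-acetyl-6,8-dihydroxy-3-methoxy-4,4-dimethylnaphthalen-1(4H)-one) F11. LiCl in DMF at 120 °C then removes the vinylogous methyl groups by SN2 attack under non-acidic conditions and gives 21.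

## Further compounds

F1 | step 2 | 2-[(2-methoxy-3,3-dimethyl-6-oxocyclohex-1-en-1-yl)methyl]-3-methoxy-6,6-dimethylcyclohex-2-en-1-one | COC1=C(CC2=C(OC)CCC(C)(C)C2=O)C(=O)CCC1(C)C
F2 | step 2 | 2,2'-methylenebis(3-methoxy-6,6-dimethylcyclohex-2-en-1-one) | COC1=C(CC2=C(OC)CCC(C)(C)C2=O)C(=O)C(C)(C)CC1
F3 | step 8 | 2,2'-methylenebis[3-methoxy-4,4-dimethyl-6,6-bis(phenylsulfanyl)cyclohex-2-en-1-one] | COC1=C(CC2=C(OC)C(C)(C)CC(Sc3ccccc3)(Sc3ccccc3)C2=O)C(=O)C(Sc2ccccc2)(Sc2ccccc2)CC1(C)C
F4 | step 8 | 2,2'-methylenebis[3-methoxy-4,4-dimethyl-6-(phenylsulfanyl)cyclohexa-2,5-dien-1-one] | COC1=C(CC2=C(OC)C(C)(C)C=C(Sc3ccccc3)C2=O)C(=O)C(Sc2ccccc2)=CC1(C)C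
F5 | step 8 | 2,2'-methylenebis[3-methoxy-4,4-dimethyl-6-(phenylsulfinyl)cyclohexa-2,5-dien-1-one] (mixture of sulfur epimers) | COC1=C(CC2=C(OC)C(C)(C)C=C(S(=O)c3ccccc3)C2=O)C(=O)C(S(=O)c2ccccc2)=CC1(C)C
F6 | step 3 | bis[2-methoxy-3,3-dimethyl-6-(trimethylsilyloxy)cyclohexa-1,5-dien-1-yl]methane | COC1=C(CC2=C(OC)C(C)(C)CC=C2O[Si](C)(C)C)C(O[Si](C)(C)C)=CCC1(C)C
F7 | step 3 | 2,2'-methylenebis(3-methoxy-4,4-dimethylcyclohexa-2,5-dien-1-one) | COC1=C(CC2=C(OC)C(C)(C)C=CC2=O)C(=O)C=CC1(C)C
F8 | step 3 | 2,2'-methylenebis(6-iodo-3-methoxy-4,4-dimethylcyclohexa-2,5-dien-1-one) | COC1=C(CC2=C(OC)C(C)(C)C=C(I)C2=O)C(=O)C(I)=CC1(C)C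
F9 | step 9 | 2,2'-methylenebis(6-hydroxy-7-iodo-3,8-dimethoxy-4,4-dimethylnaphthalen-1(4H)-one) | COc1c(I)c(O)cc2c1C(=O)C(CC1=C(OC)C(C)(C)c3cc(O)c(I)c(OC)c3C1=O)=C(OC)C2(C)C
F10 | step 9 | 2,2'-methylenebis[7-(1-ethoxyethenyl)-6-hydroxy-3,8-dimethoxy-4,4-dimethylnaphthalen-1(4H)-one] | CCOC(=C)c1c(O)cc2c(c1OC)C(=O)C(CC1=C(OC)C(C)(C)c3cc(O)c(C(=C)OCC)c(OC)c3C1=O)=C(OC)C2(C)C
F11 | step 10 | 2,2'-methylenebis(7-acetyl-6,8-dihydroxy-3-methoxy-4,4-dimethylnaphthalen-1(4H)-one) | COC1=C(CC2=C(OC)C(C)(C)c3cc(O)c(C(C)=O)c(O)c3C2=O)C(=O)c2c(O)c(C(C)=O)c(O)cc2C1(C)C
A1 | alternative 1 | dimethyl 6,6'-(2,8-dimethyl-3,7-dioxononane-2,8-diyl)bis(2,4-dihydroxybenzoate) | COC(=O)c1c(O)cc(O)cc1C(C)(C)C(=O)CCCC(=O)C(C)(C)c1cc(O)cc(O)c1C(=O)OC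
A2 | alternative 1 | 6,6'-(3,3,9,9-tetramethyl-2,4,8,10-tetraoxoundecane-1,11-diyl)bis(4-hydroxy-2H-pyran-2-one) | O=C1C=C(O)C=C(CC(=O)C(C)(C)C(=O)CCCC(=O)C(C)(C)C(=O)CC2=CC(O)=CC(=O)O2)O1
A3 | alternative 2 | 2,2'-methylenebis(3-hydroxy-6,8-dimethoxy-4,4-dimethylnaphthalen-1(4H)-one) | COc1cc(OC)c2c(c1)C(C)(C)C(O)=C(CC1=C(O)C(C)(C)c3cc(OC)cc(OC)c3C1=O)C2=O
A4 | alternative 2 | dimethyl 2,4-bis[2-(3,5-dimethoxyphenyl)-2-methylpropanoyl]pentanedioate (enolisable stereocentres, mixture) | COC(=O)C(CC(C(=O)OC)C(=O)C(C)(C)c1cc(OC)cc(OC)c1)C(=O)C(C)(C)c1cc(OC)cc(OC)c1
A5 | alternative 2 | methyl 4-(3,5-dimethoxyphenyl)-4-methyl-3-oxopentanoate | COC(=O)CC(=O)C(C)(C)c1cc(OC)cc(OC)c1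
A6 | alternative 3 | 2,2'-methylenebis(7-acetyl-8-hydroxy-3,6-dimethoxy-4,4-dimethylnaphthalen-1(4H)-one) | CC(=O)c1c(OC)cc2c(c1O)C(=O)C(CC1=C(OC)C(C)(C)c3cc(OC)c(C(C)=O)c(O)c3C1=O)=C(OC)C2(C)C
A7 | alternative 3 | dimethyl 5,5'-methylenebis(4-methoxy-2,3,3-trimethyl-6-oxocyclohexa-1,4-diene-1-carboxylate) | COC(=O)C1=C(C)C(C)(C)C(OC)=C(CC2=C(OC)C(C)(C)C(C)=C(C(=O)OC)C2=O)C1=O
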